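**Plan**

1. Locants used throughout: five-membered ring C1 (quaternary, methyl), C2 (acetate), C3 (CH2), C4 (isopropyl carbinol), C5 (ring-fusion CH); seven-membered ring C1, C5, C6 (angelate), C7 (CH2), C8 (methyl-bearing alkene carbon), C9 (alkene CH), C10 (benzoate).
2. Enabling feature: the seven-membered ring holds a single alkene, C8=C9, remote from the trans C1–C5 fusion, so this ring can be closed last from a vinyl group on C10 and a methallyl group on C6 of a trans-1,2-disubstituted cyclopentane.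
3. Retrosynthetic cuts, in order: C6–O angelate ester; C8=C9 (ring-closing metathesis); C6–C7 (methallylboration of a C6 aldehyde); C4–isopropyl (organocerium addition to a C4 ketone); C1–C10 and C5–C6 (conjugate addition–aldol on a 2-methylcyclopentenone); C1–CH3 (cross-coupling).
4. Forward: the five-membered ring comes from (R)-4-silyloxycyclopentenone 1 and is fully substituted by a three-component coupling with 1,3-dithiane and acrolein; after ester and oxidation-level adjustments the seven-membered ring is closed in step 14 and the angelate is attached last.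
5. Stereochemistry: C4 of 1 directs C5, C5 directs C1, a closed aldol transition state sets C10, hydride anti to the C10 arm sets C2, isopropyl addition anti to the C5 substituent re-sets C4 after oxidation, and the (+)-α-pinene-derived borane sets C6.

Key step: step 14

Assumption: (R)-4-[(tert-butyldimethylsilyl)oxy]cyclopent-2-en-1-one, (−)-Ipc2BOMe, 2-(trimethylsilyl)-1,3-dithiane and angelic acid are taken as commercial; CIP descriptors in the names follow the systematic locants of each name.

**Route**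

Step 1
Reactants: 1 (R)-4-[(tert-butyldimethylsilyl)oxy]cyclopent-2-en-1-one
Product: 2 (R)-4-[(tert-butyldimethylsilyl)oxy]-2-iodocyclopent-2-en-1-one
Conditions: I2, pyridine, CH2Cl2, 0 °C → rt
Reagents that add atoms: iodine, II
Why: α-Iodination of the enone by pyridine-mediated addition, iodination and elimination (Baylis–Hillman-type) is standard for 4-silyloxycyclopentenones and does not touch the C4 stereocentre.

Step 2
Reactants: 2 (R)-4-[(tert-butyldimethylsilyl)oxy]-2-iodocyclopent-2-en-1-one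
Product: 3 (R)-4-[(tert-butyldimethylsilyl)oxy]-2-methylcyclopent-2-en-1-one
Conditions: SnMe4, PdCl2(PhCN)2 (5 mol%), AsPh3, CuI, NMP, 80 °C
Reagents that add atoms: tetramethylstannane, C[Sn](C)(C)C
Why: Stille cross-coupling of the α-iodoenone, accelerated by CuI and AsPh3, installs the future C1 methyl under neutral conditions, so the base-sensitive 4-silyloxy enone keeps its configuration.

Step 3
Reactants: 3 (R)-4-[(tert-butyldimethylsilyl)oxy]-2-methylcyclopent-2-en-1-one; 4 1,3-dithiane; 5 acrolein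
Product: 8 (2S,3R,4R)-4-[(tert-butyldimethylsilyl)oxy]-3-(1,3-dithian-2-yl)-2-[(1S)-1-hydroxyprop-2-en-1-yl]-2-methylcyclopentan-1-one, via 2-lithio-1,3-dithiane 6 (not isolated), via lithium cyclopentenolate 7 (not isolated)
Conditions: 4, n-BuLi, THF, −30 °C; HMPA, then 3, −78 °C; then 5, −78 °C; aq NH4Cl at −78 °C
Reagents that add atoms: none
Why: Tandem conjugate addition–aldol (three-component coupling): the HMPA-separated lithiodithiane adds 1,4 anti to the C4 silyloxy group (sets C5), the tetrasubstituted enolate 7 attacks the aldehyde carbon of acrolein on the face opposite the new dithianyl group (sets C1, methyl cis to dithianyl), and a chair Zimmerman–Traxler arrangement with the vinyl group equatorial places the C10 hydroxyl anti to ring carbon C5 (10S).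

Step 4
Reactants: 8 (2S,3R,4R)-4-[(tert-butyldimethylsilyl)oxy]-3-(1,3-dithian-2-yl)-2-[(1S)-1-hydroxyprop-2-en-1-yl]-2-methylcyclopentan-1-one
Product: 9 (1S)-1-[(1S,2R,3R)-3-[(tert-butyldimethylsilyl)oxy]-2-(1,3-dithian-2-yl)-1-methyl-5-oxocyclopentyl]prop-2-en-1-yl benzoate
Conditions: BzCl, pyridine, DMAP (cat.), CH2Cl2, 0 °C → rt
Reagents that add atoms: benzoyl chloride, O=C(Cl)c1ccccc1
Why: DMAP-catalysed O-acylation of the only free hydroxyl installs the final C10 benzoate while C2 is still a ketone, under conditions too weakly basic for retro-aldol cleavage, and the quaternary C1 rules out β-elimination.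

Step 5
Reactants: 9 (1S)-1-[(1S,2R,3R)-3-[(tert-butyldimethylsilyl)oxy]-2-(1,3-dithian-2-yl)-1-methyl-5-oxocyclopentyl]prop-2-en-1-yl benzoate
Product: 10 (1S)-1-[(1R,2R,3R,5S)-3-[(tert-butyldimethylsilyl)oxy]-2-(1,3-dithian-2-yl)-5-hydroxy-1-methylcyclopentyl]prop-2-en-1-yl benzoate
Conditions: NaBH4, MeOH/THF, −40 °C; AcOH quench
Reagents that add atoms: none
Why: Borohydride reduction of the cyclopentanone, in which hydride should reach C2 from the face of the small C1 methyl, away from the branched C10 arm and the C4 silyloxy group, giving the alcohol cis to the C10 arm (2S); low temperature and an acidic quench are meant to prevent 1,3-benzoyl migration.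

Step 6
Reactants: 10 (1S)-1-[(1R,2R,3R,5S)-3-[(tert-butyldimethylsilyl)oxy]-2-(1,3-dithian-2-yl)-5-hydroxy-1-methylcyclopentyl]prop-2-en-1-yl benzoate
Product: 11 (1S)-1-[(1S,2R,3R,5S)-3-[(tert-butyldimethylsilyl)oxy]-2-(1,3-dithian-2-yl)-1-methyl-5-[(triisopropylsilyl)oxy]cyclopentyl]prop-2-en-1-yl benzoate
Conditions: TIPSOTf, 2,6-lutidine, CH2Cl2, 0 °C → rt
Reagents that add atoms: triisopropylsilyl trifluoromethanesulfonate, CC(C)[Si](C(C)C)(C(C)C)OS(=O)(=O)C(F)(F)F
Why: Silylation with the reactive triflate protects the hindered C2 alcohol as a triisopropylsilyl ether, which outlasts the later removal of the C4 tert-butyldimethylsilyl group and, unlike an acetate, is neither electrophilic nor a leaving group β to the coming C4 ketone.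

Step 7
Reactants: 11 (1S)-1-[(1S,2R,3R,5S)-3-[(tert-butyldimethylsilyl)oxy]-2-(1,3-dithian-2-yl)-1-methyl-5-[(triisopropylsilyl)oxy]cyclopentyl]prop-2-en-1-yl benzoate
Product: 12 (1S)-1-[(1S,2R,3R,5S)-2-(1,3-dithian-2-yl)-3-hydroxy-1-methyl-5-[(triisopropylsilyl)oxy]cyclopentyl]prop-2-en-1-yl benzoate
Conditions: HF·pyridine, pyridine, THF, 0 °C → rt
Reagents that add atoms: none
Why: Selective desilylation, since buffered HF·pyridine cleaves the secondary tert-butyldimethylsilyl ether at C4 much faster than the bulkier triisopropylsilyl ether on the neopentylic C2 oxygen and leaves benzoate and dithiane intact.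

Step 8
Reactants: 12 (1S)-1-[(1S,2R,3R,5S)-2-(1,3-dithian-2-yl)-3-hydroxy-1-methyl-5-[(triisopropylsilyl)oxy]cyclopentyl]prop-2-en-1-yl benzoate
Product: 13 (1S)-1-[(1S,2R,5S)-2-(1,3-dithian-2-yl)-1-methyl-3-oxo-5-[(triisopropylsilyl)oxy]cyclopentyl]prop-2-en-1-yl benzoate
Conditions: Dess–Martin periodinane, CH2Cl2, rt
Reagents that add atoms: none
Why: Dess–Martin oxidation gives the C4 ketone under conditions that tolerate the dithiane and the silyl ether, and the enolisable C5 centre already carries its substituent trans to the larger C1 arm.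

Step 9
Reactants: 13 (1S)-1-[(1S,2R,5S)-2-(1,3-dithian-2-yl)-1-methyl-3-oxo-5-[(triisopropylsilyl)oxy]cyclopentyl]prop-2-en-1-yl benzoate
Product: 14 (1S)-1-[(1S,2R,3R,5S)-2-(1,3-dithian-2-yl)-3-hydroxy-1-methyl-3-(propan-2-yl)-5-[(triisopropylsilyl)oxy]cyclopentyl]prop-2-en-1-yl benzoate
Conditions: i-PrMgCl, CeCl3 (anhydrous), THF, −78 °C; aq NH4Cl
Reagents that add atoms: isopropylmagnesium chloride, CC(C)[Mg]Cl
Why: Organocerium addition to a ketone, in which the weakly basic, oxophilic isopropylcerium reagent should add to the enolisable C4 carbonyl faster than to the hindered benzoate and enter anti to the adjacent C5 dithianyl group, so that isopropyl ends cis to H5 and the hydroxyl cis to the C5 substituent (4R).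

Step 10
Reactants: 14 (1S)-1-[(1S,2R,3R,5S)-2-(1,3-dithian-2-yl)-3-hydroxy-1-methyl-3-(propan-2-yl)-5-[(triisopropylsilyl)oxy]cyclopentyl]prop-2-en-1-yl benzoate
Product: 15 (1S)-1-[(1R,2R,3R,5S)-2-(1,3-dithian-2-yl)-3,5-dihydroxy-1-methyl-3-(propan-2-yl)cyclopentyl]prop-2-en-1-yl benzoate
Conditions: aq HF (48%), MeCN, rt → 40 °C
Reagents that add atoms: none
Why: Acidic fluoride cleavage of the triisopropylsilyl ether frees the C2 hydroxyl without the alkoxide that could trigger benzoyl migration from C10, and the tertiary alcohol, benzoate and dithiane tolerate aqueous HF in acetonitrile.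

Step 11
Reactants: 15 (1S)-1-[(1R,2R,3R,5S)-2-(1,3-dithian-2-yl)-3,5-dihydroxy-1-methyl-3-(propan-2-yl)cyclopentyl]prop-2-en-1-yl benzoate
Product: 16 (1S)-1-[(1R,2R,3R,5S)-5-acetoxy-2-(1,3-dithian-2-yl)-3-hydroxy-1-methyl-3-(propan-2-yl)cyclopentyl]prop-2-en-1-yl benzoate
Conditions: Ac2O, pyridine, DMAP (cat.), CH2Cl2, 0 °C → rt
Reagents that add atoms: acetic anhydride, CC(=O)OC(C)=O
Why: DMAP-catalysed acetylation is selective for the secondary C2 hydroxyl because the tertiary C4 hydroxyl, flanked by isopropyl and C5, acylates far more slowly.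

Step 12
Reactants: 16 (1S)-1-[(1R,2R,3R,5S)-5-acetoxy-2-(1,3-dithian-2-yl)-3-hydroxy-1-methyl-3-(propan-2-yl)cyclopentyl]prop-2-en-1-yl benzoate
Product: 17 (1S)-1-[(1R,2R,3R,5S)-5-acetoxy-2-formyl-3-hydroxy-1-methyl-3-(propan-2-yl)cyclopentyl]prop-2-en-1-yl benzoate
Conditions: MeI, CaCO3, MeCN/H2O (9:1), 45 °C
Reagents that add atoms: water, O
Why: Alkylative hydrolysis of the dithiane (S-methylation, then attack of water) unmasks the C6 aldehyde under buffered, near-neutral conditions that spare both esters, the tertiary alcohol and the C5 configuration.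

Step 13
Reactants: 17 (1S)-1-[(1R,2R,3R,5S)-5-acetoxy-2-formyl-3-hydroxy-1-methyl-3-(propan-2-yl)cyclopentyl]prop-2-en-1-yl benzoate; 18 3-chloro-2-methylprop-1-ene
Product: 21 (1S)-1-[(1R,2S,3R,5S)-5-acetoxy-3-hydroxy-2-[(1S)-1-hydroxy-3-methylbut-3-en-1-yl]-1-methyl-3-(propan-2-yl)cyclopentyl]prop-2-en-1-yl benzoate, via 2-methylallylmagnesium chloride 19 (not isolated), via B-methallyldiisopinocampheylborane 20 (not isolated)
Conditions: 18, Mg, THF, 0 °C; (−)-Ipc2BOMe [from (+)-α-pinene], Et2O, 0 °C → rt; then 17 (added to excess 20), −78 °C → rt; ethanolamine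
Reagents that add atoms: none
Why: Brown asymmetric methallylboration, in which the (+)-α-pinene-derived borane 20 adds through a chair transition state to the Si face of the aldehyde under reagent control to give the 6S homoallylic alcohol, and the non-oxidative ethanolamine work-up keeps acetate and benzoate intact.

Step 14
Reactants: 21 (1S)-1-[(1R,2S,3R,5S)-5-acetoxy-3-hydroxy-2-[(1S)-1-hydroxy-3-methylbut-3-en-1-yl]-1-methyl-3-(propan-2-yl)cyclopentyl]prop-2-en-1-yl benzoate
Product: 22 (1S,3R,3aS,4S,8S,8aR)-1-acetoxy-3,4-dihydroxy-6,8a-dimethyl-3-(propan-2-yl)-1,2,3,3a,4,5,8,8a-octahydroazulen-8-yl benzoate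
Conditions: second-generation Grubbs catalyst RuCl2(=CHPh)(PCy3)(H2IMes) (10 mol%), CH2Cl2 (0.002 M), 40 °C
Reagents that add atoms: none
Why: The ruthenium benzylidene first exchanges with the monosubstituted vinyl group on C10, and the resulting alkylidene at C9 adds across the 1,1-disubstituted alkene of the methallyl arm in a [2+2] step; cycloreversion of the ruthenacyclobutane delivers the C8=C9 bond and a ruthenium methylidene that loses ethylene on the next turnover. The closest known reaction type is ring-closing metathesis of 1,8-dienes to trisubstituted cycloheptenes fused to five-membered rings with second-generation ruthenium carbenes. The seven-membered ring closes between two arms already held trans on the adjacent carbons C1 and C5, so it is an ordinary ring-closing metathesis to a cycloheptene, driven by loss of ethylene, and the trans fusion is not at stake. No stereocentre is formed or touched, and the new ring alkene can only be cis within a seven-membered ring. The step needs only chemoselectivity for cyclisation over intermolecular metathesis, which high dilution and the proximity of the two arms on the cyclopentane should secure, while the allylic benzoate, the acetate and the free secondary and tertiary hydroxyls are tolerated by the catalyst.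

Step 15
Reactants: 22 (1S,3R,3aS,4S,8S,8aR)-1-acetoxy-3,4-dihydroxy-6,8a-dimethyl-3-(propan-2-yl)-1,2,3,3a,4,5,8,8a-octahydroazulen-8-yl benzoate
Product: 23 (1S,3R,3aS,4S,8S,8aR)-1-acetoxy-8-(benzoyloxy)-3-hydroxy-6,8a-dimethyl-3-(propan-2-yl)-1,2,3,3a,4,5,8,8a-octahydroazulen-4-yl (2Z)-2-methylbut-2-enoate
Conditions: angelic acid, 2,4,6-Cl3C6H2COCl, Et3N, toluene, rt; then 22, toluene, 80 °C
Reagents that add atoms: angelic acid, C/C=C(/C)C(=O)O
Why: Yamaguchi esterification through the mixed 2,4,6-trichlorobenzoic anhydride acylates the only secondary hydroxyl (C6) without a nucleophilic catalyst, conditions known to transfer the angeloyl group without isomerisation to the tiglate, while the tertiary C4 hydroxyl stays free.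

**Compound list**

1 | (R)-4-[(tert-butyldimethylsilyl)oxy]cyclopent-2-en-1-one | O=C1C=C[C@H](O[Si](C)(C)C(C)(C)C)C1 | starting material
2 | (R)-4-[(tert-butyldimethylsilyl)oxy]-2-iodocyclopent-2-en-1-one | O=C1C(I)=C[C@H](O[Si](C)(C)C(C)(C)C)C1 | intermediate
3 | (R)-4-[(tert-butyldimethylsilyl)oxy]-2-methylcyclopent-2-en-1-one | CC1=C[C@H](O[Si](C)(C)C(C)(C)C)CC1=O | intermediate
4 | 1,3-dithiane | C1CSCSC1 | starting material
5 | acrolein (prop-2-enal) | C=CC=O | starting material
6 | 2-lithio-1,3-dithiane | [Li]C1SCCCS1 | intermediate (not isolated)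
7 | lithium (3R,4R)-4-[(tert-butyldimethylsilyl)oxy]-3-(1,3-dithian-2-yl)-2-methylcyclopent-1-en-1-olate | [Li]OC1=C(C)[C@@H](C2SCCCS2)[C@H](O[Si](C)(C)C(C)(C)C)C1 | intermediate (not isolated)
8 | (2S,3R,4R)-4-[(tert-butyldimethylsilyl)oxy]-3-(1,3-dithian-2-yl)-2-[(1S)-1-hydroxyprop-2-en-1-yl]-2-methylcyclopentan-1-one | O=C1C[C@@H](O[Si](C)(C)C(C)(C)C)[C@H](C2SCCCS2)[C@@]1(C)[C@@H](O)C=C | intermediate
9 | (1S)-1-[(1S,2R,3R)-3-[(tert-butyldimethylsilyl)oxy]-2-(1,3-dithian-2-yl)-1-methyl-5-oxocyclopentyl]prop-2-en-1-yl benzoate | O=C1C[C@@H](O[Si](C)(C)C(C)(C)C)[C@H](C2SCCCS2)[C@@]1(C)[C@@H](OC(=O)c3ccccc3)C=C | intermediate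
10 | (1S)-1-[(1R,2R,3R,5S)-3-[(tert-butyldimethylsilyl)oxy]-2-(1,3-dithian-2-yl)-5-hydroxy-1-methylcyclopentyl]prop-2-en-1-yl benzoate | O[C@H]1C[C@@H](O[Si](C)(C)C(C)(C)C)[C@H](C2SCCCS2)[C@@]1(C)[C@@H](OC(=O)c3ccccc3)C=C | intermediate
11 | (1S)-1-[(1S,2R,3R,5S)-3-[(tert-butyldimethylsilyl)oxy]-2-(1,3-dithian-2-yl)-1-methyl-5-[(triisopropylsilyl)oxy]cyclopentyl]prop-2-en-1-yl benzoate | CC(C)[Si](C(C)C)(C(C)C)O[C@H]1C[C@@H](O[Si](C)(C)C(C)(C)C)[C@H](C2SCCCS2)[C@@]1(C)[C@@H](OC(=O)c3ccccc3)C=C | intermediate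
12 | (1S)-1-[(1S,2R,3R,5S)-2-(1,3-dithian-2-yl)-3-hydroxy-1-methyl-5-[(triisopropylsilyl)oxy]cyclopentyl]prop-2-en-1-yl benzoate | CC(C)[Si](C(C)C)(C(C)C)O[C@H]1C[C@@H](O)[C@H](C2SCCCS2)[C@@]1(C)[C@@H](OC(=O)c3ccccc3)C=C | intermediate
13 | (1S)-1-[(1S,2R,5S)-2-(1,3-dithian-2-yl)-1-methyl-3-oxo-5-[(triisopropylsilyl)oxy]cyclopentyl]prop-2-en-1-yl benzoate | CC(C)[Si](C(C)C)(C(C)C)O[C@H]1CC(=O)[C@H](C2SCCCS2)[C@@]1(C)[C@@H](OC(=O)c3ccccc3)C=C | intermediate
14 | (1S)-1-[(1S,2R,3R,5S)-2-(1,3-dithian-2-yl)-3-hydroxy-1-methyl-3-(propan-2-yl)-5-[(triisopropylsilyl)oxy]cyclopentyl]prop-2-en-1-yl benzoate | CC(C)[Si](C(C)C)(C(C)C)O[C@H]1C[C@@](O)(C(C)C)[C@H](C2SCCCS2)[C@@]1(C)[C@@H](OC(=O)c3ccccc3)C=C | intermediate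
15 | (1S)-1-[(1R,2R,3R,5S)-2-(1,3-dithian-2-yl)-3,5-dihydroxy-1-methyl-3-(propan-2-yl)cyclopentyl]prop-2-en-1-yl benzoate | O[C@H]1C[C@@](O)(C(C)C)[C@H](C2SCCCS2)[C@@]1(C)[C@@H](OC(=O)c3ccccc3)C=C | intermediate
16 | (1S)-1-[(1R,2R,3R,5S)-5-acetoxy-2-(1,3-dithian-2-yl)-3-hydroxy-1-methyl-3-(propan-2-yl)cyclopentyl]prop-2-en-1-yl benzoate | CC(=O)O[C@H]1C[C@@](O)(C(C)C)[C@H](C2SCCCS2)[C@@]1(C)[C@@H](OC(=O)c3ccccc3)C=C | intermediate
17 | (1S)-1-[(1R,2R,3R,5S)-5-acetoxy-2-formyl-3-hydroxy-1-methyl-3-(propan-2-yl)cyclopentyl]prop-2-en-1-yl benzoate | CC(=O)O[C@H]1C[C@@](O)(C(C)C)[C@H](C=O)[C@@]1(C)[C@@H](OC(=O)c2ccccc2)C=C | intermediate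
18 | 3-chloro-2-methylprop-1-ene | C=C(C)CCl | starting material
19 | 2-methylallylmagnesium chloride | C=C(C)C[Mg]Cl | intermediate (not isolated)
20 | (2-methylprop-2-en-1-yl)bis[(1R,2S,3R,5R)-2,6,6-trimethylbicyclo[3.1.1]heptan-3-yl]borane | CC(=C)CB([C@@H]1C[C@@H]2C[C@H]([C@H]1C)C2(C)C)[C@@H]1C[C@@H]2C[C@H]([C@H]1C)C2(C)C | intermediate (not isolated)
21 | (1S)-1-[(1R,2S,3R,5S)-5-acetoxy-3-hydroxy-2-[(1S)-1-hydroxy-3-methylbut-3-en-1-yl]-1-methyl-3-(propan-2-yl)cyclopentyl]prop-2-en-1-yl benzoate | CC(=O)O[C@H]1C[C@@](O)(C(C)C)[C@H]([C@@H](O)CC(C)=C)[C@@]1(C)[C@@H](OC(=O)c2ccccc2)C=C | intermediate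
22 | (1S,3R,3aS,4S,8S,8aR)-1-acetoxy-3,4-dihydroxy-6,8a-dimethyl-3-(propan-2-yl)-1,2,3,3a,4,5,8,8a-octahydroazulen-8-yl benzoate | O[C@H]1CC(C)=C[C@H](OC(=O)c2ccccc2)[C@@]2(C)[C@@H](OC(C)=O)C[C@@](O)(C(C)C)[C@H]12 | intermediate
23 | (1S,3R,3aS,4S,8S,8aR)-1-acetoxy-8-(benzoyloxy)-3-hydroxy-6,8a-dimethyl-3-(propan-2-yl)-1,2,3,3a,4,5,8,8a-octahydroazulen-4-yl (2Z)-2-methylbut-2-enoate | C/C=C(/C)C(=O)O[C@H]1CC(C)=C[C@H](OC(=O)c2ccccc2)[C@@]2(C)[C@@H](OC(C)=O)C[C@@](O)(C(C)C)[C@H]12 | target

**Step count and risks**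

Total steps: 15. Longest linear sequence: 15 steps (1 → 23).

Steps most likely to fail:

1. Step 3. The hard lithiodithiane may add to the carbonyl carbon instead of the β-carbon, or deprotonate the enone and cause loss of the C4 silyloxy group, and HMPA may loosen the aldol transition state and erode facial control at C10. The fallback sets out from 3 and uses a blocked, softer carbanion. 2-Lithio-2-(trimethylsilyl)-1,3-dithiane (from 2-(trimethylsilyl)-1,3-dithiane and n-BuLi, THF/HMPA, −78 °C), which is known for clean 1,4-addition, would be added to 3 and the enolate trapped with acrolein 5 to give the silylated ketol F1. Benzoylation (BzCl, pyridine, DMAP) would give the silylated benzoate F2. Buffered fluoride (Bu4NF, AcOH, THF, 0 °C) would then cleave the activated C–Si bond between the two sulfur atoms faster than the secondary O–silyl ether, and the route is rejoined at 9.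

2. Step 9. The secondary alkyl metal may enolise or reduce the hindered C4 ketone instead of adding, and approach to the face that carries the bulky C2 silyl ether may be slow. The fallback sets out from 13 and reverses the order of deprotection and addition. Cleavage of the triisopropylsilyl ether first (aq HF, MeCN) would give the hydroxy ketone F3. Excess i-PrMgCl/CeCl3 (THF, −78 °C) would then be added to this unprotected β-hydroxy ketone, whose small cerium alkoxide on the required face cannot leave and can guide the reagent to that face. The product is 15, where the route is rejoined.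

3. Step 13. Addition of the bulky borane to the doubly neopentylic aldehyde may be slow, and reagent control may be eroded if the substrate's own facial preference opposes it.

**Further compounds**

F1 | step 3 | (2S,3R,4R)-4-[(tert-butyldimethylsilyl)oxy]-2-[(1S)-1-hydroxyprop-2-en-1-yl]-2-methyl-3-[2-(trimethylsilyl)-1,3-dithian-2-yl]cyclopentan-1-one | O=C1C[C@@H](O[Si](C)(C)C(C)(C)C)[C@H](C2([Si](C)(C)C)SCCCS2)[C@@]1(C)[C@@H](O)C=C
F2 | step 3 | (1S)-1-[(1S,2R,3R)-3-[(tert-butyldimethylsilyl)oxy]-1-methyl-5-oxo-2-[2-(trimethylsilyl)-1,3-dithian-2-yl]cyclopentyl]prop-2-en-1-yl benzoate | O=C1C[C@@H](O[Si](C)(C)C(C)(C)C)[C@H](C2([Si](C)(C)C)SCCCS2)[C@@]1(C)[C@@H](OC(=O)c3ccccc3)C=C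
F3 | step 9 | (1S)-1-[(1R,2R,5S)-2-(1,3-dithian-2-yl)-5-hydroxy-1-methyl-3-oxocyclopentyl]prop-2-en-1-yl benzoate | O[C@H]1CC(=O)[C@H](C2SCCCS2)[C@@]1(C)[C@@H](OC(=O)c3ccccc3)C=C
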